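**Retrosynthetic overview**

1. The strategy rests on C8, the stereocentre whose ether oxygen is bound to the doubly ortho-substituted ring B (4-allyl-2,6-dimethoxyphenyl). C8 lies between C9 (CH2OAc) and C7 (the carbinol carbon on ring A, 3,4,5-trimethoxyphenyl), and this oxygenated C9–C8–C7 row is grown on boron, one carbon per homologation, under a single C2-symmetric diol.
2. Target ⇐ 1,3-diol (primary-selective acetylation) ⇐ 9-O-silyl carbinol (desilylation) ⇐ benzylic boronate (C7–B to C7–OH, retention) ⇐ α-chloro boronate + aryl Grignard reagent (C7–ring A bond, inversion) ⇐ C8 aryloxy boronate + LiCHCl2 (C8–C7 bond).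
3. Key disconnection: the C8 aryloxy boronate ⇐ (S,S)-diol (silyloxymethyl)boronate + CH2Cl2 (as LiCHCl2, the C8 carbon) + 4-allyl-2,6-dimethoxyphenol, forming C9–C8 and then C8–O(ring B) in one operation.
4. (Silyloxymethyl)boronate ⇐ hydroxymethyl ⇐ acetoxymethyl ⇐ bromomethyl boronate ⇐ B(OiPr)3 + CH2Br2 + (S,S)-1,2-dicyclohexylethane-1,2-diol.
5. No ring is formed on the way: rings A and B are bought, and only the dioxaborolane of the chiral director is assembled (step 1) and released again (step 9).

Key step: step 5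

Remark 1: C7, C8 and C9 are the carbinol carbon, the aryloxy-bearing carbon and the CH2O carbon; the target is the (7R,8R)-threo isomer.
Remark 2: the sense of induction is assumed to follow the empirical rule for C2-symmetric 1,2-diol boronates, by which the (S,S)-diol gives the α-chloro boronate that is (R) whenever Cl > C > B > H; the (R,R)-diol would give the mirror-image series.
Remark 3: in step 5 the α-chloro boronate is carried on as a washed crude solution without isolation, because free chloride would epimerize C8 and zinc would bind the aryloxide.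

**Step 1**
Reactants: 1 triisopropyl borate; 2 dibromomethane; 3 (1S,2S)-1,2-dicyclohexylethane-1,2-diol
Product: 6 (4S,5S)-2-(bromomethyl)-4,5-dicyclohexyl-1,3,2-dioxaborolane, via lithium (bromomethyl)triisopropoxyborate 4 (not isolated), via diisopropyl (bromomethyl)boronate 5 (not isolated)
Conditions: n-BuLi, THF, −78 °C → rt; MsOH, 0 °C; then 3, rt
Reagents that add atoms: none
Why: Bromine–lithium exchange on CH2Br2 generates LiCH2Br in the presence of the borate, which traps it as borate 4, acid releases boronate 5 and the chelating diol then displaces both isopropoxy groups (in situ halomethyllithium borylation followed by transesterification), no stereocentre being formed and those of the diol staying untouched.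

**Step 2**
Reactants: 6 (4S,5S)-2-(bromomethyl)-4,5-dicyclohexyl-1,3,2-dioxaborolane
Product: 7 [(4S,5S)-4,5-dicyclohexyl-1,3,2-dioxaborolan-2-yl]methyl acetate
Conditions: KOAc, DMF, rt → 50 °C
Reagents that add atoms: potassium acetate, CC(=O)[O-].[K+]
Why: Carboxylate substitution of an α-halo boronic ester (SN2 at the carbon next to boron), which is fast under mild conditions because the vacant boron orbital assists displacement of bromide.

**Step 3**
Reactants: 7 [(4S,5S)-4,5-dicyclohexyl-1,3,2-dioxaborolan-2-yl]methyl acetate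
Product: 8 [(4S,5S)-4,5-dicyclohexyl-1,3,2-dioxaborolan-2-yl]methanol
Conditions: K2CO3 (cat.), MeOH, 0 °C → rt; pH 7 buffer; used at once
Reagents that add atoms: none
Why: Base-catalysed transesterification (methanolysis of the acetate) frees the hydroxyl while the chelated dioxaborolane, far more stable than an acyclic methyl boronate, should stay intact.

**Step 4**
Reactants: 8 [(4S,5S)-4,5-dicyclohexyl-1,3,2-dioxaborolan-2-yl]methanol
Product: 9 (4S,5S)-2-[(tert-butyldimethylsilyloxy)methyl]-4,5-dicyclohexyl-1,3,2-dioxaborolane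
Conditions: TBSCl, imidazole, CH2Cl2, 0 °C → rt
Reagents that add atoms: tert-butyldimethylsilyl chloride, CC(C)(C)[Si](C)(C)Cl
Why: Imidazole-promoted silylation of a primary alcohol (silyl ether formation); the silyl ether tolerates LiCHCl2, the Grignard reagent and alkaline peroxide and is later removed by fluoride without harm to the allyl group or the benzylic carbinol.

**Step 5 (key step)**
Reactants: 9 (4S,5S)-2-[(tert-butyldimethylsilyloxy)methyl]-4,5-dicyclohexyl-1,3,2-dioxaborolane; 10 dichloromethane; 11 4-allyl-2,6-dimethoxyphenol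
Product: 15 (4S,5S)-2-[(1S)-1-(4-allyl-2,6-dimethoxyphenoxy)-2-(tert-butyldimethylsilyloxy)ethyl]-4,5-dicyclohexyl-1,3,2-dioxaborolane, via lithium dichloromethyl borate 12 (not isolated), via chloro boronate 13 (not isolated), via lithium aryloxide 14 (not isolated)
Conditions: CH2Cl2, n-BuLi, THF, −100 °C; 9, then ZnCl2, −100 °C → rt; pentane/aq NH4Cl wash, solvent exchange (crude 13); 14 (2 equiv, from 11 and n-BuLi, THF, 0 °C), THF/DMSO, rt → 45 °C
Reagents that add atoms: none
Why: LiCHCl2 adds to boron of 9 to give borate 12, and on warming with ZnCl2 the silyloxymethyl carbon C9 shifts from boron to the carbenoid carbon C8 with loss of the chloride that the C2-symmetric (S,S)-diol singles out, which forms the C9–C8 bond and gives chloride 13 with (1R) configuration (Matteson homologation). After the salts are washed out, aryloxide 14 adds to boron and its oxygen shifts to C8 with expulsion of the second chloride and inversion, which forms the C8–O bond to ring B and gives (1S)-15; the closest known reaction type is the displacement of α-chloro boronic esters by alkoxides and other oxygen nucleophiles, applied here to a 2,6-disubstituted aryloxide. No ring is closed. C8 is the only new stereocentre and is fixed by two events, the diol-directed choice between the two chlorides of 12 and the stereospecific inversion in the substitution. The step needs substitution at C8 to outrun epimerization of 13 by chloride and β-elimination of the C9 silyloxy group; removal of zinc and lithium chloride before the aryloxide is added, the poor leaving-group ability of silyloxide, the activation of C8 by the vacant boron orbital and the blocked ortho and para positions of the phenoxide (oxygen is its only free nucleophilic site) should secure this.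

**Step 6**
Reactants: 15 (4S,5S)-2-[(1S)-1-(4-allyl-2,6-dimethoxyphenoxy)-2-(tert-butyldimethylsilyloxy)ethyl]-4,5-dicyclohexyl-1,3,2-dioxaborolane; 10 dichloromethane
Product: 17 (4S,5S)-2-[(1R,2R)-2-(4-allyl-2,6-dimethoxyphenoxy)-3-(tert-butyldimethylsilyloxy)-1-chloropropyl]-4,5-dicyclohexyl-1,3,2-dioxaborolane, via lithium dichloromethyl borate 16 (not isolated)
Conditions: CH2Cl2, n-BuLi (1.2 equiv), THF, −100 °C; 15, then ZnCl2, −100 °C → rt; pentane/aq NH4Cl work-up, used crude
Reagents that add atoms: none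
Why: Second Matteson homologation, in which C8 migrates from boron to the new carbon C7 with retention and the (S,S)-diol again decides which chloride leaves, so that C7 is set as (R) under reagent control independently of the resident C8 centre.

**Step 7**
Reactants: 18 5-bromo-1,2,3-trimethoxybenzene
Product: 19 3,4,5-trimethoxyphenylmagnesium bromide (THF solution, titrated)
Conditions: Mg turnings, I2 (cat.), THF, rt → 50 °C
Reagents that add atoms: magnesium, [Mg]
Why: Insertion of magnesium into the aryl C–Br bond (Grignard reagent formation), to which the three methoxy groups are inert.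

**Step 8**
Reactants: 17 (4S,5S)-2-[(1R,2R)-2-(4-allyl-2,6-dimethoxyphenoxy)-3-(tert-butyldimethylsilyloxy)-1-chloropropyl]-4,5-dicyclohexyl-1,3,2-dioxaborolane; 19 3,4,5-trimethoxyphenylmagnesium bromide
Product: 21 (4S,5S)-2-[(1R,2S)-2-(4-allyl-2,6-dimethoxyphenoxy)-3-(tert-butyldimethylsilyloxy)-1-(3,4,5-trimethoxyphenyl)propyl]-4,5-dicyclohexyl-1,3,2-dioxaborolane, via bromomagnesium aryl borate 20 (not isolated)
Conditions: 19 (1.5 equiv), THF, −78 °C → rt
Reagents that add atoms: none
Why: The Grignard reagent adds to boron to give borate 20, whose aryl group shifts to C7 with expulsion of chloride and inversion (stereospecific 1,2-metallate rearrangement of an α-chloro boronic ester), which makes the C7–ring A bond with the configuration of the threo series.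

**Step 9**
Reactants: 21 (4S,5S)-2-[(1R,2S)-2-(4-allyl-2,6-dimethoxyphenoxy)-3-(tert-butyldimethylsilyloxy)-1-(3,4,5-trimethoxyphenyl)propyl]-4,5-dicyclohexyl-1,3,2-dioxaborolane
Product: 22 (1R,2R)-2-(4-allyl-2,6-dimethoxyphenoxy)-3-(tert-butyldimethylsilyloxy)-1-(3,4,5-trimethoxyphenyl)propan-1-ol
Conditions: 30% H2O2, aq NaOH, THF, 0 °C → rt
Reagents that add atoms: hydrogen peroxide, OO
Why: Alkaline peroxide oxidation of the C–B bond (hydroperoxide adds to boron and C7 shifts to oxygen with retention) should give the (7R)-carbinol and free the diol for recovery, the terminal alkene and the silyl ether being inert to these conditions.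

**Step 10**
Reactants: 22 (1R,2R)-2-(4-allyl-2,6-dimethoxyphenoxy)-3-(tert-butyldimethylsilyloxy)-1-(3,4,5-trimethoxyphenyl)propan-1-ol
Product: 23 (1R,2R)-2-(4-allyl-2,6-dimethoxyphenoxy)-1-(3,4,5-trimethoxyphenyl)propane-1,3-diol
Conditions: Bu4NF, THF, 0 °C → rt
Reagents that add atoms: none
Why: Fluoride-induced cleavage of the Si–O bond (desilylation), driven by the strong Si–F bond, which touches neither stereocentre.

**Step 11**
Reactants: 23 (1R,2R)-2-(4-allyl-2,6-dimethoxyphenoxy)-1-(3,4,5-trimethoxyphenyl)propane-1,3-diol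
Product: 24 (2R,3R)-2-(4-allyl-2,6-dimethoxyphenoxy)-3-hydroxy-3-(3,4,5-trimethoxyphenyl)propyl acetate
Conditions: AcCl (1.05 equiv), 2,4,6-collidine, CH2Cl2, −78 °C
Reagents that add atoms: acetyl chloride, CC(=O)Cl
Why: Kinetically controlled esterification of the unhindered primary hydroxyl with an acyl chloride and a hindered pyridine base at low temperature, the secondary benzylic hydroxyl being shielded by ring A and by the 2,6-dimethoxyaryloxy group.

**Compound list**

1 | triisopropyl borate | CC(C)OB(OC(C)C)OC(C)C | starting material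
2 | dibromomethane | BrCBr | starting material
3 | (1S,2S)-1,2-dicyclohexylethane-1,2-diol | O[C@@H](C1CCCCC1)[C@H](C1CCCCC1)O | starting material
4 | lithium (bromomethyl)triisopropoxyborate | [Li+].BrC[B-](OC(C)C)(OC(C)C)OC(C)C | intermediate (not isolated)
5 | diisopropyl (bromomethyl)boronate | BrCB(OC(C)C)OC(C)C | intermediate (not isolated)
6 | (4S,5S)-2-(bromomethyl)-4,5-dicyclohexyl-1,3,2-dioxaborolane | BrCB1O[C@@H](C2CCCCC2)[C@H](C2CCCCC2)O1 | intermediate
7 | [(4S,5S)-4,5-dicyclohexyl-1,3,2-dioxaborolan-2-yl]methyl acetate | CC(=O)OCB1O[C@@H](C2CCCCC2)[C@H](C2CCCCC2)O1 | intermediate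
8 | [(4S,5S)-4,5-dicyclohexyl-1,3,2-dioxaborolan-2-yl]methanol | OCB1O[C@@H](C2CCCCC2)[C@H](C2CCCCC2)O1 | intermediate
9 | (4S,5S)-2-[(tert-butyldimethylsilyloxy)methyl]-4,5-dicyclohexyl-1,3,2-dioxaborolane | CC(C)(C)[Si](C)(C)OCB1O[C@@H](C2CCCCC2)[C@H](C2CCCCC2)O1 | intermediate
10 | dichloromethane | ClCCl | starting material
11 | 4-allyl-2,6-dimethoxyphenol | C=CCc1cc(OC)c(O)c(OC)c1 | starting material
12 | lithium (4S,5S)-2-[(tert-butyldimethylsilyloxy)methyl]-2-(dichloromethyl)-4,5-dicyclohexyl-1,3,2-dioxaborolan-2-uide | [Li+].CC(C)(C)[Si](C)(C)OC[B-]1(C(Cl)Cl)O[C@@H](C2CCCCC2)[C@H](C2CCCCC2)O1 | intermediate (not isolated)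
13 | (4S,5S)-2-[(1R)-2-(tert-butyldimethylsilyloxy)-1-chloroethyl]-4,5-dicyclohexyl-1,3,2-dioxaborolane | Cl[C@@H](CO[Si](C)(C)C(C)(C)C)B1O[C@@H](C2CCCCC2)[C@H](C2CCCCC2)O1 | intermediate (not isolated)
14 | lithium 4-allyl-2,6-dimethoxyphenoxide | [Li+].C=CCc1cc(OC)c([O-])c(OC)c1 | intermediate (not isolated)
15 | (4S,5S)-2-[(1S)-1-(4-allyl-2,6-dimethoxyphenoxy)-2-(tert-butyldimethylsilyloxy)ethyl]-4,5-dicyclohexyl-1,3,2-dioxaborolane | C=CCc1cc(OC)c(O[C@H](CO[Si](C)(C)C(C)(C)C)B2O[C@@H](C3CCCCC3)[C@H](C3CCCCC3)O2)c(OC)c1 | intermediate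
16 | lithium (4S,5S)-2-[(1S)-1-(4-allyl-2,6-dimethoxyphenoxy)-2-(tert-butyldimethylsilyloxy)ethyl]-2-(dichloromethyl)-4,5-dicyclohexyl-1,3,2-dioxaborolan-2-uide | [Li+].C=CCc1cc(OC)c(O[C@H](CO[Si](C)(C)C(C)(C)C)[B-]2(C(Cl)Cl)O[C@@H](C3CCCCC3)[C@H](C3CCCCC3)O2)c(OC)c1 | intermediate (not isolated)
17 | (4S,5S)-2-[(1R,2R)-2-(4-allyl-2,6-dimethoxyphenoxy)-3-(tert-butyldimethylsilyloxy)-1-chloropropyl]-4,5-dicyclohexyl-1,3,2-dioxaborolane | C=CCc1cc(OC)c(O[C@H](CO[Si](C)(C)C(C)(C)C)[C@H](Cl)B2O[C@@H](C3CCCCC3)[C@H](C3CCCCC3)O2)c(OC)c1 | intermediate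
18 | 5-bromo-1,2,3-trimethoxybenzene | COc1cc(Br)cc(OC)c1OC | starting material
19 | 3,4,5-trimethoxyphenylmagnesium bromide | COc1cc([Mg]Br)cc(OC)c1OC | intermediate
20 | bromomagnesium (4S,5S)-2-[(1R,2R)-2-(4-allyl-2,6-dimethoxyphenoxy)-3-(tert-butyldimethylsilyloxy)-1-chloropropyl]-4,5-dicyclohexyl-2-(3,4,5-trimethoxyphenyl)-1,3,2-dioxaborolan-2-uide | Br[Mg+].C=CCc1cc(OC)c(O[C@H](CO[Si](C)(C)C(C)(C)C)[C@H](Cl)[B-]2(c3cc(OC)c(OC)c(OC)c3)O[C@@H](C4CCCCC4)[C@H](C4CCCCC4)O2)c(OC)c1 | intermediate (not isolated)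
21 | (4S,5S)-2-[(1R,2S)-2-(4-allyl-2,6-dimethoxyphenoxy)-3-(tert-butyldimethylsilyloxy)-1-(3,4,5-trimethoxyphenyl)propyl]-4,5-dicyclohexyl-1,3,2-dioxaborolane | C=CCc1cc(OC)c(O[C@H](CO[Si](C)(C)C(C)(C)C)[C@@H](c2cc(OC)c(OC)c(OC)c2)B3O[C@@H](C4CCCCC4)[C@H](C4CCCCC4)O3)c(OC)c1 | intermediate
22 | (1R,2R)-2-(4-allyl-2,6-dimethoxyphenoxy)-3-(tert-butyldimethylsilyloxy)-1-(3,4,5-trimethoxyphenyl)propan-1-ol | C=CCc1cc(OC)c(O[C@H](CO[Si](C)(C)C(C)(C)C)[C@H](O)c2cc(OC)c(OC)c(OC)c2)c(OC)c1 | intermediate
23 | (1R,2R)-2-(4-allyl-2,6-dimethoxyphenoxy)-1-(3,4,5-trimethoxyphenyl)propane-1,3-diol | C=CCc1cc(OC)c(O[C@H](CO)[C@H](O)c2cc(OC)c(OC)c(OC)c2)c(OC)c1 | intermediate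
24 | (2R,3R)-2-(4-allyl-2,6-dimethoxyphenoxy)-3-hydroxy-3-(3,4,5-trimethoxyphenyl)propyl acetate | C=CCc1cc(OC)c(O[C@H](COC(C)=O)[C@H](O)c2cc(OC)c(OC)c(OC)c2)c(OC)c1 | target

**Step count and risks**

Total step count: 11. Longest linear sequence: 10 steps (steps 1 to 6 and 8 to 11, from triisopropyl borate); step 7 is a one-step side branch.

Step 5 is the step most likely to fail. The crowded aryloxide may displace the secondary chloride so slowly that chloride-induced epimerization at C8 or β-elimination of the silyloxy group from the borate overtakes substitution. The fallback sets out from phenol 11 and comes back at carbinol 22; it makes the C8–O bond by Mitsunobu inversion on a glycerate and sets C7 by a reagent-controlled ketone reduction. Methyl (S)-2,3-dihydroxypropanoate F1 (bought) is silylated at the primary hydroxyl (TBSCl, imidazole, CH2Cl2, 0 °C) to methyl (S)-3-(tert-butyldimethylsilyloxy)-2-hydroxypropanoate F2. Mitsunobu coupling of this ester with 11 (PPh3, diisopropyl azodicarboxylate, toluene, 0 °C → rt) should give, with inversion, methyl (R)-2-(4-allyl-2,6-dimethoxyphenoxy)-3-(tert-butyldimethylsilyloxy)propanoate F3. MeNH(OMe)·HCl and i-PrMgCl (THF, −20 °C) convert it into (R)-2-(4-allyl-2,6-dimethoxyphenoxy)-3-(tert-butyldimethylsilyloxy)-N-methoxy-N-methylpropanamide F4, and Grignard reagent 19 (THF, 0 °C) then gives (R)-2-(4-allyl-2,6-dimethoxyphenoxy)-3-(tert-butyldimethylsilyloxy)-1-(3,4,5-trimethoxyphenyl)propan-1-one F5. Corey–Bakshi–Shibata reduction with BH3·SMe2 and (R)-1-methyl-3,3-diphenyltetrahydro-1H,3H-pyrrolo[1,2-c][1,3,2]oxazaborole (toluene, −20 °C) should deliver hydride under catalyst control to give the (7R)-carbinol 22.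

Step 8 comes second. In borate 20 the boron and the C8 aryloxy group are 1,2-related, so β-elimination of the aryloxide may compete with aryl migration, and crowding may slow the transfer of the electron-rich aryl group. The fallback sets out from chloro boronate 17 and comes back at carbinol 22; it moves C7 to the aldehyde level and forms the C7–ring A bond by carbonyl addition. Buffered oxidation of 17 (H2O2, pH 8 phosphate buffer, THF, 0 °C) should give (R)-2-(4-allyl-2,6-dimethoxyphenoxy)-3-(tert-butyldimethylsilyloxy)propanal F6 with release of diol 3. Addition of 19 under chelation control (MgBr2·OEt2, CH2Cl2, −78 °C), with magnesium bridging the aldehyde oxygen and the C8 ether oxygen, should then favour the threo carbinol 22.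

Step 11 comes third. Discrimination between the two hydroxyls may be incomplete, or the acetyl group may migrate from O9 to O7. The fallback sets out from silyl ether 22 and comes back at target 24; it blocks O7 with an ester that can be removed in the presence of an acetate. Chloroacetic anhydride, pyridine and 4-(dimethylamino)pyridine (CH2Cl2, 0 °C) give (1R,2R)-2-(4-allyl-2,6-dimethoxyphenoxy)-3-(tert-butyldimethylsilyloxy)-1-(3,4,5-trimethoxyphenyl)propyl chloroacetate F7. HF·pyridine (THF, 0 °C) frees the primary hydroxyl to give (1R,2R)-2-(4-allyl-2,6-dimethoxyphenoxy)-3-hydroxy-1-(3,4,5-trimethoxyphenyl)propyl chloroacetate F8. Ac2O and pyridine give (1R,2R)-3-acetoxy-2-(4-allyl-2,6-dimethoxyphenoxy)-1-(3,4,5-trimethoxyphenyl)propyl chloroacetate F9, and thiourea with NaHCO3 (EtOH, 50 °C) should remove only the chloroacetyl group to give 24.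

**Further compounds**

F1 | step 5 | methyl (S)-2,3-dihydroxypropanoate (bought) | COC(=O)[C@@H](O)CO
F2 | step 5 | methyl (S)-3-(tert-butyldimethylsilyloxy)-2-hydroxypropanoate | COC(=O)[C@@H](O)CO[Si](C)(C)C(C)(C)C
F3 | step 5 | methyl (R)-2-(4-allyl-2,6-dimethoxyphenoxy)-3-(tert-butyldimethylsilyloxy)propanoate | C=CCc1cc(OC)c(O[C@H](CO[Si](C)(C)C(C)(C)C)C(=O)OC)c(OC)c1
F4 | step 5 | (R)-2-(4-allyl-2,6-dimethoxyphenoxy)-3-(tert-butyldimethylsilyloxy)-N-methoxy-N-methylpropanamide | C=CCc1cc(OC)c(O[C@H](CO[Si](C)(C)C(C)(C)C)C(=O)N(C)OC)c(OC)c1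
F5 | step 5 | (R)-2-(4-allyl-2,6-dimethoxyphenoxy)-3-(tert-butyldimethylsilyloxy)-1-(3,4,5-trimethoxyphenyl)propan-1-one | C=CCc1cc(OC)c(O[C@H](CO[Si](C)(C)C(C)(C)C)C(=O)c2cc(OC)c(OC)c(OC)c2)c(OC)c1
F6 | step 8 | (R)-2-(4-allyl-2,6-dimethoxyphenoxy)-3-(tert-butyldimethylsilyloxy)propanal | C=CCc1cc(OC)c(O[C@H](CO[Si](C)(C)C(C)(C)C)C=O)c(OC)c1
F7 | step 11 | (1R,2R)-2-(4-allyl-2,6-dimethoxyphenoxy)-3-(tert-butyldimethylsilyloxy)-1-(3,4,5-trimethoxyphenyl)propyl chloroacetate | C=CCc1cc(OC)c(O[C@H](CO[Si](C)(C)C(C)(C)C)[C@H](OC(=O)CCl)c2cc(OC)c(OC)c(OC)c2)c(OC)c1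
F8 | step 11 | (1R,2R)-2-(4-allyl-2,6-dimethoxyphenoxy)-3-hydroxy-1-(3,4,5-trimethoxyphenyl)propyl chloroacetate | C=CCc1cc(OC)c(O[C@H](CO)[C@H](OC(=O)CCl)c2cc(OC)c(OC)c(OC)c2)c(OC)c1
F9 | step 11 | (1R,2R)-3-acetoxy-2-(4-allyl-2,6-dimethoxyphenoxy)-1-(3,4,5-trimethoxyphenyl)propyl chloroacetate | C=CCc1cc(OC)c(O[C@H](COC(C)=O)[C@H](OC(=O)CCl)c2cc(OC)c(OC)c(OC)c2)c(OC)c1
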